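The data were generated by integration on assumed constants.

If I follow one molecule of substrate through these flasks, I ask first whether the time still matters, and then where the molecule sits once it no longer does.

| flask | substrate | temperature | remark | time |
|---|---|---|---|---|
| north-east | 1.7 M | 30 °C | run made earlier |  |
| east | 2.6 M | 48 °C | run made earlier |  |
| Wednesday's | 1.2 M | 60 °C |  | 8.0 min |
| Friday's | 1.2 M | 35 °C |  | 8.0 min |

| run | time / min | target / % |
|---|---|---|
| north-east | 0.417 | 36.1 |
| north-east | 0.833 | 26.4 |
| north-east | 2.00 | 18.3 |
| north-east | 5.00 | 18.3 |
| east | 0.333 | 41.5 |
| east | 0.833 | 41.2 |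
| east | 1.50 | 41.8 |
| east | 2.50 | 41.1 |

(standard deviation of a reading: 0.5 percentage points)



- which of the two there is more of at the end, Wednesday's (target / isomer of the product)
- which of the two there is more of at the end, Friday's (target / isomer of the product)
- how much target is there at the end, in percent of the substrate charged: Wednesday's
- how much target is there at the end, in percent of the substrate charged: Friday's

In the north-east run target falls from 36.1% to 18.3% by 2.00 min and reads 18.3% at 5.00 min, while the east run, hotter and with more substrate charged, is flat within the scatter from its first reading. The 8.0 min of the new flasks is longer than the north-east approach, and both new flasks are hotter than the north-east run, so I expect thermodynamic rather than kinetic control at the end of both.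

The question then becomes the molecule's chance of standing as target, which I write as the plateau odds, [target] over the remainder of the charge. These read 0.224 at 30 °C and 0.706 at 48 °C. I assume the charge does not move them, though these two runs cannot test that.

How do the odds change with temperature? I take the logarithm of the odds as straight in inverse temperature, and R times its fall per unit of inverse temperature, the odds heat 51.7 kJ mol⁻¹, gives 0.312 for Friday's flask and 1.42 for Wednesday's. Taking the remainder to be chiefly isomer of the product, I commit to isomer on Friday's with 23.8% target, and to target on Wednesday's with 58.7%.

The forecast says target at 58.7% for Wednesday's and isomer of the product with 23.8% target for Friday's, and adds of the hot flask: “That extrapolation is less certain.”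

Wednesday's flask gives 51.7% target and 16.2% isomer, with 31% substrate left, so its odds are 1.07 against my 1.42. Friday's flask gives 24.5% target and 58.0% isomer, odds 0.324 against my 0.312.

    substrate ⇌ target (K = 1.80, k = 0.174 s⁻¹, Ea = 76.0 kJ mol⁻¹, ΔH = −3.00 kJ mol⁻¹)
    target ⇌ isomer of the product (K = 2.37, k = 0.0225 s⁻¹, Ea = 95.0 kJ mol⁻¹, ΔH = −69.0 kJ mol⁻¹)
    isomer of the product ⇌ substrate (k = 0.0126 s⁻¹, Ea = 85.0 kJ mol⁻¹)
    substrate ⇌ dormant form (K = 0.290, k = 0.00527 s⁻¹, Ea = 80.0 kJ mol⁻¹, ΔH = −88.0 kJ mol⁻¹)
    (constants at 35 °C)

In Friday's flask the relaxation half-life of target and isomer by that step alone, both ways together, is 0.361 min, short against the asked 8.0 min, and at 80.0 min target still stands at 24.5%. For the same flask as Friday's run at 10 °C, the odds heat gives 5.00% target, and that flask holds 5.35% target.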